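## The problem

Compound 21 is a single carbocycle, a cyclohex-2-en-1-one, so no ring fusion has to be planned. The difficulty is that five of the six ring carbons are functionalised in a fixed order: ketone at C1, hydroxymethyl at C2, isobutyrate at C4, isopropyl at C5 and an (E)-4-hydroxy-2-methylbut-2-enoate at C6. C4 (S), C5 (S) and C6 (R) are contiguous stereocentres; the C4 oxygen is cis and the C6 oxygen trans to the isopropyl group. C5 lies between the two carbinol carbons, so the event that sets C5 is best placed to set both neighbours. C6 is α to the ketone and its trans relation to C5 should survive equilibration, whereas C4 cannot be corrected later and must be set directly. Two different acyl groups go onto two secondary oxygens while two primary allylic alcohols stay free, which fixes the order of acylations and calls for a small set of protecting groups. The fragile elements are the γ-acyloxy enone (loss of the C4 and C6 oxygens leads to a phenol), the base-labile α'-acyloxy ketone, the Baylis–Hillman-type alcohol at C2 and the E-enoate side chain. The enabling feature is the array C1(O)–C2=C3–C4(O) next to a C5–C6 unit that carries carbon beside oxygen: this is the footprint of a 2-pyrone whose lactone spans C1 and C4, joined to the two carbons of a β-isopropyl enol ether.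

## Retrosynthesis

**21 ⇒ 20.** Only two O–Si bonds are cut. Both primary allylic alcohols are released together in the last step under buffered acidic fluoride, so that no free hydroxyl is present while esters are being made. The precursor 20 is no simpler in skeleton, but the forward step asks only for desilylation without acyl migration.

**20 ⇒ 14 + 18.** The C6–O acyl bond is cut. This ester is α to the ketone and the most base-labile, so it is made last among the acylations, after all aqueous-base chemistry. The cut removes the whole side chain; acid 18 comes in two steps from aldehyde 15 and ylide 16 through ester 17, where the C2'=C3' bond is cut by a Wittig reaction. The forward reaction must acylate a hindered α-ketol without enolising C6 and without isomerising the enoate.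

**14 ⇒ 13 ⇒ 12 ⇒ 11.** The benzylic ether bond at C6 and the silyl ether are cut, then the C2–C7 bond, by a Morita–Baylis–Hillman hydroxymethylation of enone 11. Adding C7 to a finished enone is preferred to carrying it in the diene, which would need a less activated, more substituted pyrone, and to a two-step halogenation and cross-coupling. The hydroxymethylation is placed while C6 is still an ether, so the aqueous nucleophilic catalyst never meets an α'-acyloxy ketone; the price is one silylation (12 to 13).

**11 ⇒ 10.** The C4–O acyl bond is cut. In 10 the two ring oxygens are already distinguished: C4 is a free alcohol and C6 a 4-methoxybenzyl ether, so no selectivity is required of the acylation.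

**10 ⇒ 8 (through 9) ⇒ 7.** Both C1–carboxyl bonds are cut: the ketone is traced to a malonic acid, and the diacid 8 to the lactone ester 7. Oxidative bis-decarboxylation is preferred to mono-decarboxylation followed by enolate oxidation. A carbanion at C1 would expel the C6 alkoxide by E1cB and the C4 oxygen by vinylogous elimination, and the ring would aromatise. The forward reaction must oxidise C1 without allylic transposition to C3 and without touching the free C4 hydroxyl.

**7 ⇒ 5 + 6.** The C1–C6 and C4–C5 bonds (target numbering) are cut by a retro-[4+2] reaction. No other cut in the route removes as much: the ring, three oxygen-bearing carbons and all three stereocentres fall back to two achiral components, the purchased pyrone 6 and the E-enol ether 5. The forward cycloaddition must be regioselective, endo-selective for the alkoxy group, stereospecific for the E-alkene and face-selective under a chiral Lewis acid.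

**5 ⇒ 3 + 4; 3 ⇒ 1 (through 2).** The vinyl C–O bond is cut, giving alcohol 4 and E-iodide 3, which comes from alkyne 1 through alkenylzirconocene 2. A stereodefined coupling is preferred to acetal elimination or allyl ether isomerisation, which would give E/Z mixtures; the E geometry becomes the trans C5/C6 relation.

## Roads not taken

**Alternative 1:** The cuts are C6–C1 and C4–C3. 2-Isopropylpropane-1,3-diol A1 and 2-methylenepropane-1,3-diyl diacetate A2 would be joined twice by iridium-catalysed dehydrogenation–allylation, closing the ring as the trans diol A3 with an exocyclic methylene on the future C2.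
- Merits: no protecting groups; the ring and both carbinol centres come from catalyst control; C7 is present from the start. In this respect it is better than the chosen plan, which spends three steps (4, 5 and 7) removing one carbon at C1 and adding another at C2.
- Weak points: A3 has neither the ketone nor the ring alkene. The two halves of A3 differ only in whether the hydroxyl is cis or trans to the isopropyl group. On that small difference one would have to decide which hydroxyl receives which acyl group and which allylic methylene becomes the ketone, then move the alkene into the ring and hydroxylate its carbon. The second allylation as a ring closure would also have to be shown.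
- Comparison: the chosen plan answers with an adduct 7 in which the C1 and C4 oxygens are already placed at the ends of the alkene and the C4 and C6 oxygens are chemically different from the outset.

**Alternative 2:** The cuts are C5–isopropyl and C6–O. Copper-catalysed enantioselective 1,4-addition of diisopropylzinc A5 to one enone of 4,4-dimethoxycyclohexa-2,5-dien-1-one A4, then silylation and peracid oxidation of the enolate, would give the trans hydroxy ketone A6.
- Merits: a cheap symmetrical starting material; the ring, the C1 ketone and the C2=C3 alkene are there from the beginning and no carbon is excised. The asymmetric step belongs to a reaction class that is better established than a face-selective cycloaddition with a 1,2-disubstituted enol ether. In this it is the stronger plan.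
- Weak points: C4 arrives at the ketone oxidation level. Unmasking gives an ene-dione one elimination away from a hydroquinone, and its C4 carbonyl must be reduced regio- and stereoselectively beside the C1 ketone, or the two must be separated by extra redox and protection steps. A secondary alkylzinc is also a less reactive nucleophile than a primary one, and C7 must still be added.
- Comparison: the chosen plan delivers C4 as an alcohol, cis to isopropyl by a concerted mechanism and already distinguished from the C6 oxygen. It pays for this with the decarboxylative unmasking of C1.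

**Alternative 3:** The cut is C5–C6. The Z-vinylglyoxal A7 would close by a Lewis acid-promoted intramolecular carbonyl-ene reaction, aldehyde as enophile and prenyl group as ene, to the hydroxy enone A8 with an isopropenyl group at C5.
- Merits: A8 already carries C7, the isobutyrate and the ketone. Only alkene hydrogenation, C6 acylation and desilylation would remain; this is the best endgame of the four plans and needs neither carbon excision nor hydroxymethylation.
- Weak points: A7 is hard to make and to keep. Its aldehyde hydrates, its Z-enone can isomerise, and its isobutyrate is doubly allylic and can be ionised by the Lewis acid that the cyclisation needs. C5 and C6 are set relative to C4 through a flexible transition state with no compelling bias for the 4,5-cis arrangement, and the isopropenyl group must be reduced beside the enone.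
- Comparison: the chosen plan builds its key step from two stable, simple partners and takes the relative configuration from a suprafacial cycloaddition, not from a conformational preference. It is longer after the ring is closed.

Key step: step 3

Assumption: the (R)-binaphthol ligand is written for step 3 on the premise that it shields the pyrone face leading to 7; if the sense of induction is the opposite, the (S)-ligand is used and nothing else changes.

## Route

Step 1
Reactants: 1 3-methylbut-1-yne
Product: 3 (E)-1-iodo-3-methylbut-1-ene, via alkenylzirconocene chloride 2 (not isolated)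
Conditions: Cp2Zr(H)Cl (1.1 equiv), CH2Cl2, rt; then I2, 0 °C
Reagents that add atoms: Cp2Zr(H)Cl (atoms retained in 2 only), SMILES [H][Zr](Cl)(C1C=CC=C1)C1C=CC=C1; iodine, SMILES II
Why: Hydrozirconation of a terminal alkyne is a syn addition that places zirconium on the terminal carbon, and iodinolysis of the C–Zr bond goes with retention, so only the E-iodide should form; the volatile product is carried on as a solution.

Step 2
Reactants: 3 (E)-1-iodo-3-methylbut-1-ene; 4 4-methoxybenzyl alcohol
Product: 5 (E)-1-[(4-methoxybenzyl)oxy]-3-methylbut-1-ene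
Conditions: CuI (10 mol%), 3,4,7,8-tetramethyl-1,10-phenanthroline (20 mol%), Cs2CO3, PhMe, 80 °C
Reagents that add atoms: none
Why: Copper-catalysed Ullmann-type C–O coupling of alkenyl iodides with primary alcohols retains the alkene geometry, so the E-enol ether that encodes the trans C5/C6 relation should be obtained stereodefined.

Step 3
Reactants: 5 (E)-1-[(4-methoxybenzyl)oxy]-3-methylbut-1-ene; 6 methyl 2-oxo-2H-pyran-3-carboxylate
Product: 7 methyl (1S,4R,7S,8R)-7-isopropyl-8-[(4-methoxybenzyl)oxy]-3-oxo-2-oxabicyclo[2.2.2]oct-5-ene-4-carboxylate (8-alkoxy endo, syn to C5=C6; 7-isopropyl exo, syn to the lactone bridge)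
Conditions: Yb(OTf)3 (20 mol%), (R)-BINOL (24 mol%), i-Pr2NEt (50 mol%), 4 Å MS, CH2Cl2, −20 °C → rt
Reagents that add atoms: none
Why: Trivalent ytterbium chelates the lactone and ester carbonyls of 6, lowers the diene LUMO and holds the binaphtholate over one face of the pyrone; the reaction type is the known Lewis acid-catalysed inverse-electron-demand Diels–Alder reaction of 3-alkoxycarbonyl-2-pyrones with enol ethers, here with a 1,2-disubstituted partner. The nucleophilic isopropyl-bearing carbon of 5 bonds to pyrone C6 and the oxygen-bearing carbon to pyrone C3, a regiochemistry fixed by the matched polarisation of both partners. The cyclohexene ring is closed by a concerted, asynchronous, suprafacial [4+2] cycloaddition (in the stepwise limit a 6-exo-trig closure of the malonate-type enolate onto the oxocarbenium ion), which leaves the lactone as a two-atom bridge. Suprafacial addition to the E-alkene makes the C7 isopropyl and C8 alkoxy groups trans. The alkoxy group should take the endo position under the diene, as enol ethers do with this pyrone, which puts the isopropyl group on the lactone side, cis to the bridgehead C1–O bond. The two bridgeheads are set together by the pyrone face that is attacked, and the ligand chooses that face. The step thus needs regio-, endo- and facial selectivity, which come from the substrates, the alkoxy group and the catalyst in turn; the amine and molecular sieves keep protic acid away from 5 and 7.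

Step 4
Reactants: 7 methyl (1S,4R,7S,8R)-7-isopropyl-8-[(4-methoxybenzyl)oxy]-3-oxo-2-oxabicyclo[2.2.2]oct-5-ene-4-carboxylate
Product: 8 (4S,5S,6R)-4-hydroxy-5-isopropyl-6-[(4-methoxybenzyl)oxy]cyclohex-2-ene-1,1-dicarboxylic acid
Conditions: LiOH·H2O (8 equiv), THF/H2O, rt → 50 °C; then 1 M HCl to pH 3, 0 °C, used crude
Reagents that add atoms: lithium hydroxide, SMILES [Li+].[OH-]
Why: Saponification opens the strained lactone by acyl–oxygen fission, so the C4–O bond and its configuration are kept, and then cleaves the methyl ester; C1 is quaternary, so no enolate can form and neither elimination nor epimerisation is possible.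

Step 5
Reactants: 8 (4S,5S,6R)-4-hydroxy-5-isopropyl-6-[(4-methoxybenzyl)oxy]cyclohex-2-ene-1,1-dicarboxylic acid
Product: 10 (4S,5S,6R)-4-hydroxy-5-isopropyl-6-[(4-methoxybenzyl)oxy]cyclohex-2-en-1-one, via gem-diacetate 9 (not isolated)
Conditions: Pb(OAc)4 (2.5 equiv), pyridine (3 equiv), PhH, rt → 40 °C; then 1 M aq. HCl, THF, rt
Reagents that add atoms: lead tetraacetate, SMILES CC(=O)O[Pb](OC(C)=O)(OC(C)=O)OC(C)=O; water, SMILES O
Why: Oxidative bis-decarboxylation of a disubstituted malonic acid by tetravalent lead (two Kochi-type oxidative decarboxylations) should give the acylal 9, which mild acid hydrolyses to the ketone. No carbanion is formed at C1, so the C6 ether cannot be lost by E1cB, and the stereocentres at C4–C6 are not involved.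

Step 6
Reactants: 10 (4S,5S,6R)-4-hydroxy-5-isopropyl-6-[(4-methoxybenzyl)oxy]cyclohex-2-en-1-one
Product: 11 (4S,5S,6R)-4-(isobutyryloxy)-5-isopropyl-6-[(4-methoxybenzyl)oxy]cyclohex-2-en-1-one
Conditions: (i-PrCO)2O, Et3N, DMAP (cat.), CH2Cl2, 0 °C → rt
Reagents that add atoms: isobutyric anhydride, SMILES CC(C)C(=O)OC(=O)C(C)C
Why: DMAP-catalysed acylation of the only free hydroxyl; C5 carries no leaving group, so neither enolate of the ketone can expel the new γ-ester.

Step 7
Reactants: 11 (4S,5S,6R)-4-(isobutyryloxy)-5-isopropyl-6-[(4-methoxybenzyl)oxy]cyclohex-2-en-1-one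
Product: 12 (4S,5S,6R)-2-(hydroxymethyl)-4-(isobutyryloxy)-5-isopropyl-6-[(4-methoxybenzyl)oxy]cyclohex-2-en-1-one
Conditions: 37% aq. HCHO, DMAP (0.5 equiv), THF/H2O, rt
Reagents that add atoms: formaldehyde, SMILES C=O
Why: Morita–Baylis–Hillman reaction: DMAP adds to C3, the enolate is hydroxymethylated at C2 and the catalyst is expelled; cyclohexenones with oxygen substituents at C4 and C6 are known substrates, and at this stage C6 carries an ether, not a hydrolysable ester.

Step 8
Reactants: 12 (4S,5S,6R)-2-(hydroxymethyl)-4-(isobutyryloxy)-5-isopropyl-6-[(4-methoxybenzyl)oxy]cyclohex-2-en-1-one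
Product: 13 (4S,5S,6R)-2-{[(tert-butyldimethylsilyl)oxy]methyl}-4-(isobutyryloxy)-5-isopropyl-6-[(4-methoxybenzyl)oxy]cyclohex-2-en-1-one
Conditions: TBSCl, imidazole, CH2Cl2, 0 °C
Reagents that add atoms: tert-butyldimethylsilyl chloride, SMILES CC(C)(C)[Si](C)(C)Cl
Why: Routine silylation of the only hydroxyl, a primary allylic alcohol, so that the C6 oxygen can later be acylated alone.

Step 9
Reactants: 13 (4S,5S,6R)-2-{[(tert-butyldimethylsilyl)oxy]methyl}-4-(isobutyryloxy)-5-isopropyl-6-[(4-methoxybenzyl)oxy]cyclohex-2-en-1-one
Product: 14 (4S,5R,6R)-2-{[(tert-butyldimethylsilyl)oxy]methyl}-6-hydroxy-4-(isobutyryloxy)-5-isopropylcyclohex-2-en-1-one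
Conditions: DDQ (1.5 equiv), CH2Cl2/pH 7 buffer (10:1), 0 °C → rt
Reagents that add atoms: none
Why: Oxidative cleavage of the 4-methoxybenzyl ether by hydride abstraction and hydrolysis of the oxocarbenium ion; the ester, silyl ether and electron-poor enone are inert, and the change of descriptor at C5 reflects ligand priorities only.

Step 10
Reactants: 15 (tert-butyldimethylsilyloxy)acetaldehyde; 16 ethyl 2-(triphenylphosphoranylidene)propanoate
Product: 17 ethyl (E)-4-[(tert-butyldimethylsilyl)oxy]-2-methylbut-2-enoate
Conditions: CH2Cl2, rt
Reagents that add atoms: none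
Why: Wittig reaction of a stabilised, α-branched ylide with an aliphatic aldehyde, which should give the E-trisubstituted enoate.

Step 11
Reactants: 17 ethyl (E)-4-[(tert-butyldimethylsilyl)oxy]-2-methylbut-2-enoate
Product: 18 (E)-4-[(tert-butyldimethylsilyl)oxy]-2-methylbut-2-enoic acid
Conditions: LiOH·H2O, THF/H2O, rt; then 1 M HCl to pH 4, 0 °C
Reagents that add atoms: lithium hydroxide, SMILES [Li+].[OH-]
Why: Ester saponification; the primary silyl ether and the E-alkene are stable to aqueous hydroxide at room temperature.

Step 12
Reactants: 18 (E)-4-[(tert-butyldimethylsilyl)oxy]-2-methylbut-2-enoic acid; 14 (4S,5R,6R)-2-{[(tert-butyldimethylsilyl)oxy]methyl}-6-hydroxy-4-(isobutyryloxy)-5-isopropylcyclohex-2-en-1-one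
Product: 20 (4S,5S,6R)-2-{[(tert-butyldimethylsilyl)oxy]methyl}-6-{[(E)-4-[(tert-butyldimethylsilyl)oxy]-2-methylbut-2-enoyl]oxy}-4-(isobutyryloxy)-5-isopropylcyclohex-2-en-1-one, via mixed anhydride 19 (not isolated)
Conditions: 2,4,6-Cl3C6H2COCl, Et3N, PhMe, rt; then 14, DMAP, rt
Reagents that add atoms: 2,4,6-trichlorobenzoyl chloride (atoms retained in 19 only), SMILES O=C(Cl)c1c(Cl)cc(Cl)cc1Cl
Why: Yamaguchi esterification: the mixed anhydride passes the enoyl group through an acyl-DMAP intermediate to the hindered α-ketol; the E-enoate is the thermodynamic isomer, and the trans C5/C6 arrangement is the preferred one should C6 enolise.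

Step 13
Reactants: 20 (4S,5S,6R)-2-{[(tert-butyldimethylsilyl)oxy]methyl}-6-{[(E)-4-[(tert-butyldimethylsilyl)oxy]-2-methylbut-2-enoyl]oxy}-4-(isobutyryloxy)-5-isopropylcyclohex-2-en-1-one
Product: 21 (4S,5S,6R)-2-(hydroxymethyl)-6-{[(E)-4-hydroxy-2-methylbut-2-enoyl]oxy}-4-(isobutyryloxy)-5-isopropylcyclohex-2-en-1-one (CNP0254776.1)
Conditions: HF·pyridine, pyridine, THF, 0 °C → rt
Reagents that add atoms: none
Why: Buffered HF·pyridine removes both primary silyl ethers under weakly acidic conditions in which esters neither hydrolyse nor migrate; the E side chain cannot lactonise.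

## Compound list

1 | 3-methylbut-1-yne | CC(C)C#C | starting material
2 | (E)-chlorobis(cyclopentadienyl)(3-methylbut-1-en-1-yl)zirconium | CC(C)/C=C/[Zr](Cl)(C1C=CC=C1)C1C=CC=C1 | intermediate (not isolated)
3 | (E)-1-iodo-3-methylbut-1-ene | CC(C)/C=C/I | intermediate
4 | 4-methoxybenzyl alcohol | COc1ccc(CO)cc1 | starting material
5 | (E)-1-[(4-methoxybenzyl)oxy]-3-methylbut-1-ene | COc1ccc(CO/C=C/C(C)C)cc1 | intermediate
6 | methyl 2-oxo-2H-pyran-3-carboxylate | COC(=O)C1=CC=COC1=O | starting material
7 | methyl (1S,4R,7S,8R)-7-isopropyl-8-[(4-methoxybenzyl)oxy]-3-oxo-2-oxabicyclo[2.2.2]oct-5-ene-4-carboxylate | COc1ccc(CO[C@H]2[C@@]3(C(=O)OC)C=C[C@H](OC3=O)[C@@H]2C(C)C)cc1 | intermediate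
8 | (4S,5S,6R)-4-hydroxy-5-isopropyl-6-[(4-methoxybenzyl)oxy]cyclohex-2-ene-1,1-dicarboxylic acid | COc1ccc(CO[C@H]2C(C(=O)O)(C(=O)O)C=C[C@H](O)[C@@H]2C(C)C)cc1 | intermediate
9 | (4S,5S,6R)-4-hydroxy-5-isopropyl-6-[(4-methoxybenzyl)oxy]cyclohex-2-ene-1,1-diyl diacetate | COc1ccc(CO[C@H]2C(OC(C)=O)(OC(C)=O)C=C[C@H](O)[C@@H]2C(C)C)cc1 | intermediate (not isolated)
10 | (4S,5S,6R)-4-hydroxy-5-isopropyl-6-[(4-methoxybenzyl)oxy]cyclohex-2-en-1-one | COc1ccc(CO[C@H]2C(=O)C=C[C@H](O)[C@@H]2C(C)C)cc1 | intermediate
11 | (4S,5S,6R)-4-(isobutyryloxy)-5-isopropyl-6-[(4-methoxybenzyl)oxy]cyclohex-2-en-1-one | COc1ccc(CO[C@H]2C(=O)C=C[C@H](OC(=O)C(C)C)[C@@H]2C(C)C)cc1 | intermediate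
12 | (4S,5S,6R)-2-(hydroxymethyl)-4-(isobutyryloxy)-5-isopropyl-6-[(4-methoxybenzyl)oxy]cyclohex-2-en-1-one | COc1ccc(CO[C@H]2C(=O)C(CO)=C[C@H](OC(=O)C(C)C)[C@@H]2C(C)C)cc1 | intermediate
13 | (4S,5S,6R)-2-{[(tert-butyldimethylsilyl)oxy]methyl}-4-(isobutyryloxy)-5-isopropyl-6-[(4-methoxybenzyl)oxy]cyclohex-2-en-1-one | COc1ccc(CO[C@H]2C(=O)C(CO[Si](C)(C)C(C)(C)C)=C[C@H](OC(=O)C(C)C)[C@@H]2C(C)C)cc1 | intermediate
14 | (4S,5R,6R)-2-{[(tert-butyldimethylsilyl)oxy]methyl}-6-hydroxy-4-(isobutyryloxy)-5-isopropylcyclohex-2-en-1-one | O[C@H]1C(=O)C(CO[Si](C)(C)C(C)(C)C)=C[C@H](OC(=O)C(C)C)[C@@H]1C(C)C | intermediate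
15 | (tert-butyldimethylsilyloxy)acetaldehyde | CC(C)(C)[Si](C)(C)OCC=O | starting material
16 | ethyl 2-(triphenylphosphoranylidene)propanoate | CCOC(=O)C(C)=P(c1ccccc1)(c1ccccc1)c1ccccc1 | starting material
17 | ethyl (E)-4-[(tert-butyldimethylsilyl)oxy]-2-methylbut-2-enoate | CCOC(=O)/C(C)=C/CO[Si](C)(C)C(C)(C)C | intermediate
18 | (E)-4-[(tert-butyldimethylsilyl)oxy]-2-methylbut-2-enoic acid | OC(=O)/C(C)=C/CO[Si](C)(C)C(C)(C)C | intermediate
19 | (E)-4-[(tert-butyldimethylsilyl)oxy]-2-methylbut-2-enoic 2,4,6-trichlorobenzoic anhydride | CC(C)(C)[Si](C)(C)OC/C=C(\C)C(=O)OC(=O)c1c(Cl)cc(Cl)cc1Cl | intermediate (not isolated)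
20 | (4S,5S,6R)-2-{[(tert-butyldimethylsilyl)oxy]methyl}-6-{[(E)-4-[(tert-butyldimethylsilyl)oxy]-2-methylbut-2-enoyl]oxy}-4-(isobutyryloxy)-5-isopropylcyclohex-2-en-1-one | C/C(=C\CO[Si](C)(C)C(C)(C)C)C(=O)O[C@H]1C(=O)C(CO[Si](C)(C)C(C)(C)C)=C[C@H](OC(=O)C(C)C)[C@@H]1C(C)C | intermediate
21 | (4S,5S,6R)-2-(hydroxymethyl)-6-{[(E)-4-hydroxy-2-methylbut-2-enoyl]oxy}-4-(isobutyryloxy)-5-isopropylcyclohex-2-en-1-one | C/C(=C\CO)C(=O)O[C@H]1C(=O)C(CO)=C[C@H](OC(=O)C(C)C)[C@@H]1C(C)C | target

## Step count and least certain steps

Total: 13 steps. Longest linear sequence: 11 steps (steps 1–9, 12 and 13, from alkyne 1); the side-chain acid 18 takes 2 steps (10 and 11).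

**Step 3 (key step).**
- What may go wrong: the isopropyl group sits on the bond-forming nucleophilic carbon, so the cycloaddition may be slow under a mild chiral Lewis acid. Long exposure invites CO2 extrusion from the adduct. A stepwise zwitterionic path with bond rotation would erode the trans C7/C8 relation, and facial discrimination for a 1,2-disubstituted enol ether may be incomplete.
- Fallback: stereocontrol is moved from the catalyst to a resolution. Starting from 5 and 6, the cycloaddition is run without a chiral ligand, at about 10–12 kbar in CH2Cl2 or with Yb(OTf)3 alone, to give the racemic endo adduct F1. Saponification as in step 4 gives the racemic hydroxy diacid F2. Crystallisation with one antipode of 1-phenylethylamine (whichever forms the less soluble salt with 8) should give the diastereomerically pure ammonium salt F3, and acidification returns to the route at 8.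

**Step 5.**
- What may go wrong: after the first decarboxylation the C1 radical or cation is allylic, so acetate may be delivered to C3; that allylic transposition gives a conjugated acid which cannot lose its second carboxyl. Oxidation of the free allylic C4 alcohol by tetravalent lead and relactonisation of the cis hydroxy acid are further risks.
- Fallback: the oxidation is done at the bridgehead of the re-formed bicycle, where the radical is orthogonal to the alkene and cannot transpose. Starting from 8, carbodiimide lactonisation (EDC·HCl, CH2Cl2, dilute) gives the bridgehead acid F4. Oxalyl chloride, then the sodium salt of N-hydroxypyridine-2-thione, gives the Barton ester F5. Photolysis under O2 with t-BuSH and a P(OMe)3 work-up gives the bridgehead hydroxy lactone F6 (Barton decarboxylative hydroxylation). LiBH4 opens it to the triol F7, and NaIO4 cleaves the 1,2-diol to return to the route at 10.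

**Step 7.**
- What may go wrong: addition of the nucleophilic catalyst to C3 is hindered by the C4 ester and the cis isopropyl group; a slow reaction means long contact with aqueous base, with hydrolysis of the isobutyrate or enolisation at C6.
- Fallback: C7 is introduced by cross-coupling. Starting from 11, I2 and pyridine in CH2Cl2 give the 2-iodoenone F8; Stille coupling with (tributylstannyl)methanol (Pd(PPh3)4, dioxane, 80 °C) returns to the route at 12.

**Step 12.**
- What may go wrong: acylation of the hindered α-ketol may be slow, and under amine base the activated enoic acid may deconjugate or isomerise through a dienolate while C6 enolises.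
- Fallback: the side chain is built on the ring oxygen. Starting from 14, acylation with 2-(diethoxyphosphoryl)propanoic acid (DCC, DMAP cat.) gives the phosphonate ester F9; Horner–Wadsworth–Emmons reaction with aldehyde 15 under Masamune–Roush conditions (LiCl, i-Pr2NEt, MeCN) returns to the route at 20.

## Further compounds

F1 | step 3 | racemic methyl 7-isopropyl-8-[(4-methoxybenzyl)oxy]-3-oxo-2-oxabicyclo[2.2.2]oct-5-ene-4-carboxylate (7 and its enantiomer, 1:1) | COc1ccc(CO[C@H]2[C@@]3(C(=O)OC)C=C[C@H](OC3=O)[C@@H]2C(C)C)cc1.COc1ccc(CO[C@@H]2[C@]3(C(=O)OC)C=C[C@@H](OC3=O)[C@H]2C(C)C)cc1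
F2 | step 3 | racemic 4-hydroxy-5-isopropyl-6-[(4-methoxybenzyl)oxy]cyclohex-2-ene-1,1-dicarboxylic acid (8 and its enantiomer, 1:1) | COc1ccc(CO[C@H]2C(C(=O)O)(C(=O)O)C=C[C@H](O)[C@@H]2C(C)C)cc1.COc1ccc(CO[C@@H]2C(C(=O)O)(C(=O)O)C=C[C@@H](O)[C@H]2C(C)C)cc1
F3 | step 3 | 1-phenylethylammonium hydrogen (4S,5S,6R)-4-hydroxy-5-isopropyl-6-[(4-methoxybenzyl)oxy]cyclohex-2-ene-1,1-dicarboxylate (1:1 salt of 8; configuration of the amine not encoded in the SMILES) | CC([NH3+])c1ccccc1.COc1ccc(CO[C@H]2C(C(=O)[O-])(C(=O)O)C=C[C@H](O)[C@@H]2C(C)C)cc1
F4 | step 5 | (1S,4R,7S,8R)-7-isopropyl-8-[(4-methoxybenzyl)oxy]-3-oxo-2-oxabicyclo[2.2.2]oct-5-ene-4-carboxylic acid | COc1ccc(CO[C@H]2[C@@]3(C(=O)O)C=C[C@H](OC3=O)[C@@H]2C(C)C)cc1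
F5 | step 5 | 2-thioxopyridin-1(2H)-yl ester (Barton ester) of F4 | COc1ccc(CO[C@H]2[C@@]3(C(=O)ON4C=CC=CC4=S)C=C[C@H](OC3=O)[C@@H]2C(C)C)cc1
F6 | step 5 | (1S,4S,7S,8R)-4-hydroxy-7-isopropyl-8-[(4-methoxybenzyl)oxy]-2-oxabicyclo[2.2.2]oct-5-en-3-one | COc1ccc(CO[C@H]2[C@@]3(O)C=C[C@H](OC3=O)[C@@H]2C(C)C)cc1
F7 | step 5 | (1R,4S,5S,6R)-1-(hydroxymethyl)-5-isopropyl-6-[(4-methoxybenzyl)oxy]cyclohex-2-ene-1,4-diol | COc1ccc(CO[C@H]2[C@](O)(CO)C=C[C@H](O)[C@@H]2C(C)C)cc1
F8 | step 7 | (4R,5S,6R)-2-iodo-4-(isobutyryloxy)-5-isopropyl-6-[(4-methoxybenzyl)oxy]cyclohex-2-en-1-one | COc1ccc(CO[C@H]2C(=O)C(I)=C[C@H](OC(=O)C(C)C)[C@@H]2C(C)C)cc1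
F9 | step 12 | 2-(diethoxyphosphoryl)propanoate ester of 14 at the C6 oxygen (epimers at the phosphonate carbon) | CCOP(=O)(OCC)C(C)C(=O)O[C@H]1C(=O)C(CO[Si](C)(C)C(C)(C)C)=C[C@H](OC(=O)C(C)C)[C@@H]1C(C)C
A1 | alternative 1 | 2-isopropylpropane-1,3-diol | CC(C)C(CO)CO
A2 | alternative 1 | 2-methylenepropane-1,3-diyl diacetate | CC(=O)OCC(=C)COC(C)=O
A3 | alternative 1 | (1S,3S)-2-isopropyl-5-methylenecyclohexane-1,3-diol | O[C@H]1CC(=C)C[C@H](O)C1C(C)C
A4 | alternative 2 | 4,4-dimethoxycyclohexa-2,5-dien-1-one | COC1(OC)C=CC(=O)C=C1
A5 | alternative 2 | diisopropylzinc | CC(C)[Zn]C(C)C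
A6 | alternative 2 | (5R,6R)-6-hydroxy-5-isopropyl-4,4-dimethoxycyclohex-2-en-1-one (5,6-trans) | O[C@H]1C(=O)C=CC(OC)(OC)[C@@H]1C(C)C
A7 | alternative 3 | (5R,3Z)-3-{[(tert-butyldimethylsilyl)oxy]methyl}-7-methyl-1,2-dioxoocta-3,6-dien-5-yl 2-methylpropanoate | O=CC(=O)/C(CO[Si](C)(C)C(C)(C)C)=C\[C@H](OC(=O)C(C)C)C=C(C)C
A8 | alternative 3 | (4S,5R,6R)-2-{[(tert-butyldimethylsilyl)oxy]methyl}-6-hydroxy-4-(isobutyryloxy)-5-(prop-1-en-2-yl)cyclohex-2-en-1-one (4,5-cis, 5,6-trans) | O[C@H]1C(=O)C(CO[Si](C)(C)C(C)(C)C)=C[C@H](OC(=O)C(C)C)[C@@H]1C(C)=C
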